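## Retrosynthetic overview

Labels used below: C1 lactone O–CH, C2=C3(CH3), C4 (OAc), C5–C6(CH3) oxirane, C7, C8, C9 (angelate), C10 ring-fusion CH, C11(=C13H2), C12 lactone C=O.

1. Last C–O bonds: the C4 acetate and the C5/C6 oxirane (hydroxyl-directed, vanadium) on a macrocyclic dienol; the C9 angelate by Mitsunobu C–O formation with inversion.
2. Ten-membered ring (second ring): C4–C5 by Nozaki–Hiyama–Kishi closure of a Z-vinyl iodide onto an enal.
3. Lactone (first ring): C1–C10 by indium Barbier allylation of a C1–C4 enal with a 2-(bromomethyl)enoate, then O–C12 lactonisation; C10 and C1 are relayed from C9.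
4. Key disconnection: the C9–O bond of an α-alkoxy aldehyde, made by a new enamine-catalysed α-tert-butoxylation; ring order lactone → carbocycle → oxirane.

Assumption: in the Barbier step the aldehyde adds to the alkene face anti to the C9 tert-butoxy group (C9–H eclipsing the alkene); the route is drawn for this facial sense.

## Route

Step 1
Reactants: 1 2-(3-chloropropyl)-1,3-dioxolane; 2 propyne
Product: 6 (5Z)-6-iodo-5-methylhex-5-enal, via Grignard reagent 3 (not isolated), via vinylcopper 4 (not isolated), via iodo acetal 5 (not isolated)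
Conditions: Mg, THF, 45 °C; CuBr·SMe2, Et2O/Me2S, −45 °C; 2, −25 °C; I2, THF, −50 → 0 °C; then 2 M HCl, THF, rt
Reagents that add atoms: iodine (II); water (O)
Why: Normant carbocupration: the alkylcopper adds syn across propyne with copper on the terminal carbon, iodinolysis with retention gives the Z-vinyl iodide (iodine cis to the chain), and acid hydrolysis of the dioxolane then frees the aldehyde.

Step 2
Reactants: 6 (5Z)-6-iodo-5-methylhex-5-enal
Product: 7 (2S,5Z)-2-tert-butoxy-6-iodo-5-methylhex-5-enal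
Conditions: PhCO3t-Bu (1.3 equiv), (S)-α,α-diphenylprolinol trimethylsilyl ether (20 mol%), hydroquinone (10 mol%), toluene/(CF3)2CHOH 4:1, 0 °C
Reagents that add atoms: tert-butyl peroxybenzoate (CC(C)(C)OOC(=O)c1ccccc1)
Why: Proposed new method: the amine forms the E-enamine of 6, whose β-carbon attacks the peroxide oxygen that bears the tert-butyl group (SN2 at oxygen, benzoate leaving, the fluoro alcohol hydrogen-bonding to the perester carbonyl) on the face not shielded by the diphenyl(silyloxy)methyl group, so that iminium hydrolysis releases the 2S ether and sets C9 as the relay centre for C10 and C1; closest known reaction type: diarylprolinol silyl ether catalysed α-benzoyloxylation of aldehydes with dibenzoyl peroxide, together with the tert-butoxylation of Grignard reagents by this same perester.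

Step 3
Reactants: 7 (2S,5Z)-2-tert-butoxy-6-iodo-5-methylhex-5-enal; 8 methyl acrylate
Product: 9 methyl (4S,7Z)-4-tert-butoxy-3-hydroxy-8-iodo-7-methyl-2-methylideneoct-7-enoate (C3 epimers)
Conditions: DABCO (1 equiv), 8 (neat, 5 equiv), MeOH (cat.), rt, 3 d
Reagents that add atoms: none
Why: Morita–Baylis–Hillman reaction of the electrophilic α-alkoxy aldehyde; the new carbinol (C10) forms as an epimer mixture that does not matter because it becomes sp2 in step 4, and C9 is not touched.

Step 4
Reactants: 9 methyl (4S,7Z)-4-tert-butoxy-3-hydroxy-8-iodo-7-methyl-2-methylideneoct-7-enoate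
Product: 10 methyl (2Z,4S,7Z)-2-(bromomethyl)-4-tert-butoxy-8-iodo-7-methylocta-2,7-dienoate
Conditions: NBS, Me2S, CH2Cl2, 0 °C → rt
Reagents that add atoms: N-bromosuccinimide (O=C1CCC(=O)N1Br)
Why: Corey–Kim-type activation of the allylic alcohol as an alkoxysulfonium salt and SN2' attack of bromide give the rearranged primary allylic bromide with the thermodynamically preferred 2Z geometry (chain cis to CH2Br), the geometry the chair transition state of step 7 needs.

Step 5
Reactants: 11 1,1-dimethoxypropan-2-one; 12 vinylmagnesium bromide (CH2=CHMgBr)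
Product: 13 1,1-dimethoxy-2-methylbut-3-en-2-ol (racemic)
Conditions: THF, 0 °C; aq. NH4Cl
Reagents that add atoms: none
Why: Grignard 1,2-addition to the activated α,α-dialkoxy ketone; the tertiary carbinol is racemic and its stereocentre is erased in step 6.

Step 6
Reactants: 13 1,1-dimethoxy-2-methylbut-3-en-2-ol
Product: 14 (2E)-4,4-dimethoxy-3-methylbut-2-enal
Conditions: [C5H5NH][CrO3Cl] (pyridinium chlorochromate), NaOAc, 4 Å MS, CH2Cl2, rt
Reagents that add atoms: pyridinium chlorochromate ([O-][Cr](=O)(=O)Cl.c1cc[nH+]cc1)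
Why: Babler–Dauben oxidative transposition: the chromate ester of the tertiary allylic alcohol undergoes a [3,3] shift and the primary chromate is oxidised to the enal, the E isomer (formyl trans to the bulky acetal carbon) being favoured and purified by chromatography.

Step 7
Reactants: 10 methyl (2Z,4S,7Z)-2-(bromomethyl)-4-tert-butoxy-8-iodo-7-methylocta-2,7-dienoate; 14 (2E)-4,4-dimethoxy-3-methylbut-2-enal
Product: 16 (4R,5S)-4-[(1S,4Z)-1-tert-butoxy-5-iodo-4-methylpent-4-en-1-yl]-5-[(1E)-3,3-dimethoxy-2-methylprop-1-en-1-yl]-3-methylideneoxolan-2-one, via hydroxy ester 15 (not isolated)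
Conditions: In powder, THF/aq. NaH2PO4–Na2HPO4 (pH 7) 3:1, rt; then PPTS (cat.), CH2Cl2, rt
Reagents that add atoms: none
Why: Indium Barbier 2-(alkoxycarbonyl)allylation through a closed chair transition state: the 2Z bromide (chain cis to CH2In) gives the syn γ-adduct, which lactonises to the cis-4,5-disubstituted α-methylene lactone, while C9–H eclipses the alkene (allylic 1,3-strain) and the aldehyde adds anti to the tert-butoxy group, setting C10 (R) and C1 (S) from 9S; vinyl iodide and acetal are inert to indium at pH 7.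

Step 8
Reactants: 16 the lactone of step 7
Product: 17 (2E)-3-[(2S,3R)-3-[(1S,4Z)-1-hydroxy-5-iodo-4-methylpent-4-en-1-yl]-4-methylidene-5-oxooxolan-2-yl]-2-methylprop-2-enal
Conditions: CF3CO2H/CH2Cl2 1:2, H2O (5 equiv), anisole, 0 °C → rt
Reagents that add atoms: water (O)
Why: Acidolysis (E1 loss of 2-methylpropene) of the tert-butyl ether and acid-catalysed hydrolysis of the dimethyl acetal occur together; no stereocentre is touched, and the E-enal cannot cyclise onto C1–O.

Step 9
Reactants: 17 the hydroxy enal lactone of step 8; 18 angelic acid, (2Z)-2-methylbut-2-enoic acid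
Product: 19 (1R,4Z)-5-iodo-4-methyl-1-[(2S,3R)-2-[(1E)-2-methyl-3-oxoprop-1-en-1-yl]-4-methylidene-5-oxooxolan-3-yl]pent-4-en-1-yl (2Z)-2-methylbut-2-enoate
Conditions: PPh3, DIAD, toluene, −20 → 0 °C
Reagents that add atoms: none
Why: Mitsunobu esterification: the C9 oxyphosphonium ion is displaced by angelate in an SN2 step with inversion (9S to 9R), a C–O bond formation that installs the ester and corrects C9 at once under neutral cold conditions that do not isomerise the Z acid to tiglate.

Step 10
Reactants: 19 the angelate of step 9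
Product: 20 (3aR,4R,7Z,9S,10E,11aS)-9-hydroxy-7,10-dimethyl-3-methylidene-2-oxo-2,3,3a,4,5,6,9,11a-octahydrocyclodeca[b]furan-4-yl (2Z)-2-methylbut-2-enoate
Conditions: CrCl2 (6 equiv), NiCl2 (2 mol%), N-[2-((4S)-4-isopropyl-4,5-dihydrooxazol-2-yl)-6-methylphenyl]methanesulfonamide (6.6 equiv; the ligand antipode matched for the 9S carbinol is used), Et3N, MeCN/THF, 2 mM, rt
Reagents that add atoms: none
Why: Nozaki–Hiyama–Kishi reaction: NiCl2-catalysed formation of the alkenylchromium from the Z-vinyl iodide with retention and its 1,2-addition to the enal close the ten-membered ring at C4–C5 under high dilution, the carbinol C4 (position 9 of the fused name, S) being set by the chiral sulfonamide ligand on chromium, and the organochromium tolerates the lactone and both esters.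

Step 11
Reactants: 20 the macrocyclic dienol of step 10
Product: 21 (3aR,4R,7S,8R,9R,10E,11aS)-7,8-epoxy-9-hydroxy-7,10-dimethyl-3-methylidene-2-oxo-2,3,3a,4,5,6,7,8,9,11a-decahydrocyclodeca[b]furan-4-yl (2Z)-2-methylbut-2-enoate
Conditions: VO(acac)2 (10 mol%), t-BuOOH (1.5 equiv), CH2Cl2, 0 °C
Reagents that add atoms: tert-butyl hydroperoxide (CC(C)(C)OO)
Why: Vanadium-catalysed hydroxyl-directed epoxidation: the vanadate ester of the C4 hydroxyl delivers oxygen to the electron-rich Z-trisubstituted C5=C6 bond on the face cis to the hydroxyl (the cis preference of this reagent with medium-ring Z-cycloalkenols, opposite to peracids), setting C5 (R) and C6 (S), while the E-alkene next to the lactone oxygen and the two acrylate-type alkenes are electron-poor and react more slowly.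

Step 12
Reactants: 21 the epoxy alcohol of step 11
Product: 22 (3aR,4R,7S,8R,9R,10E,11aS)-9-acetoxy-7,8-epoxy-7,10-dimethyl-3-methylidene-2-oxo-2,3,3a,4,5,6,7,8,9,11a-decahydrocyclodeca[b]furan-4-yl (2Z)-2-methylbut-2-enoate (target)
Conditions: Ac2O, pyridine, DMAP (cat.), CH2Cl2, 0 °C → rt
Reagents that add atoms: acetic anhydride (CC(=O)OC(C)=O)
Why: DMAP-catalysed acylation of the secondary alcohol with retention gives the acetate; the mild base leaves oxirane, angelate and methylene lactone intact.

## Compound list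

1 | 2-(3-chloropropyl)-1,3-dioxolane | ClCCCC1OCCO1 | starting material
2 | propyne | CC#C | starting material
3 | [3-(1,3-dioxolan-2-yl)propyl]magnesium chloride | Cl[Mg]CCCC1OCCO1 | intermediate
4 | [(1Z)-5-(1,3-dioxolan-2-yl)-2-methylpent-1-en-1-yl]copper | [Cu]/C=C(/C)CCCC1OCCO1 | intermediate
5 | 2-[(4Z)-5-iodo-4-methylpent-4-en-1-yl]-1,3-dioxolane | I/C=C(/C)CCCC1OCCO1 | intermediate
6 | (5Z)-6-iodo-5-methylhex-5-enal | I/C=C(/C)CCCC=O | intermediate
7 | (2S,5Z)-2-tert-butoxy-6-iodo-5-methylhex-5-enal | I/C=C(/C)CC[C@H](OC(C)(C)C)C=O | intermediate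
8 | methyl acrylate | C=CC(=O)OC | starting material
9 | methyl (4S,7Z)-4-tert-butoxy-3-hydroxy-8-iodo-7-methyl-2-methylideneoct-7-enoate (C3 epimers) | COC(=O)C(=C)C(O)[C@@H](OC(C)(C)C)CC/C(C)=C\I | intermediate
10 | methyl (2Z,4S,7Z)-2-(bromomethyl)-4-tert-butoxy-8-iodo-7-methylocta-2,7-dienoate | COC(=O)/C(CBr)=C/[C@@H](OC(C)(C)C)CC/C(C)=C\I | intermediate
11 | 1,1-dimethoxypropan-2-one | CC(=O)C(OC)OC | starting material
12 | vinylmagnesium bromide (CH2=CHMgBr) | C=C[Mg]Br | starting material
13 | 1,1-dimethoxy-2-methylbut-3-en-2-ol (racemic) | C=CC(C)(O)C(OC)OC | intermediate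
14 | (2E)-4,4-dimethoxy-3-methylbut-2-enal | O=C/C=C(\C)C(OC)OC | intermediate
15 | methyl (3S,4S,5E)-3-[(1S,4Z)-1-tert-butoxy-5-iodo-4-methylpent-4-en-1-yl]-4-hydroxy-7,7-dimethoxy-6-methyl-2-methylidenehept-5-enoate | COC(=O)C(=C)[C@H]([C@@H](OC(C)(C)C)CC/C(C)=C\I)[C@@H](O)/C=C(\C)C(OC)OC | intermediate
16 | (4R,5S)-4-[(1S,4Z)-1-tert-butoxy-5-iodo-4-methylpent-4-en-1-yl]-5-[(1E)-3,3-dimethoxy-2-methylprop-1-en-1-yl]-3-methylideneoxolan-2-one | C=C1C(=O)O[C@@H](/C=C(\C)C(OC)OC)[C@H]1[C@@H](OC(C)(C)C)CC/C(C)=C\I | intermediate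
17 | (2E)-3-[(2S,3R)-3-[(1S,4Z)-1-hydroxy-5-iodo-4-methylpent-4-en-1-yl]-4-methylidene-5-oxooxolan-2-yl]-2-methylprop-2-enal | C=C1C(=O)O[C@@H](/C=C(\C)C=O)[C@H]1[C@@H](O)CC/C(C)=C\I | intermediate
18 | angelic acid, (2Z)-2-methylbut-2-enoic acid | C/C=C(/C)C(O)=O | starting material
19 | (1R,4Z)-5-iodo-4-methyl-1-[(2S,3R)-2-[(1E)-2-methyl-3-oxoprop-1-en-1-yl]-4-methylidene-5-oxooxolan-3-yl]pent-4-en-1-yl (2Z)-2-methylbut-2-enoate | C=C1C(=O)O[C@@H](/C=C(\C)C=O)[C@H]1[C@H](OC(=O)/C(C)=C\C)CC/C(C)=C\I | intermediate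
20 | (3aR,4R,7Z,9S,10E,11aS)-9-hydroxy-7,10-dimethyl-3-methylidene-2-oxo-2,3,3a,4,5,6,9,11a-octahydrocyclodeca[b]furan-4-yl (2Z)-2-methylbut-2-enoate | C=C1C(=O)O[C@H]2/C=C(\C)[C@@H](O)/C=C(/C)CC[C@@H](OC(=O)/C(C)=C\C)[C@@H]12 | intermediate
21 | (3aR,4R,7S,8R,9R,10E,11aS)-7,8-epoxy-9-hydroxy-7,10-dimethyl-3-methylidene-2-oxo-2,3,3a,4,5,6,7,8,9,11a-decahydrocyclodeca[b]furan-4-yl (2Z)-2-methylbut-2-enoate | C=C1C(=O)O[C@H]2/C=C(\C)[C@@H](O)[C@H]3O[C@@]3(C)CC[C@@H](OC(=O)/C(C)=C\C)[C@@H]12 | intermediate
22 | (3aR,4R,7S,8R,9R,10E,11aS)-9-acetoxy-7,8-epoxy-7,10-dimethyl-3-methylidene-2-oxo-2,3,3a,4,5,6,7,8,9,11a-decahydrocyclodeca[b]furan-4-yl (2Z)-2-methylbut-2-enoate | C=C1C(=O)O[C@H]2/C=C(\C)[C@@H](OC(C)=O)[C@H]3O[C@@]3(C)CC[C@@H](OC(=O)/C(C)=C\C)[C@@H]12 | target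

## Step count and risks

Total step count: 12. Longest linear sequence: 10 (steps 1–4 and 7–12); steps 5 and 6 make the enal partner 14.

Steps most likely to fail:

Step 2 (the proposed α-tert-butoxylation; the perester may be too weak an electrophile for the enamine or may transfer benzoate). Fallback with known chemistry, setting out from 6 and coming back to the route at 17: aldehyde 6 is α-oxyaminated with TEMPO under CuCl2 and chiral imidazolidinone trifluoroacetate catalysis in air (antipode that gives 2S) to the α-aminoxy aldehyde F1; the same Morita–Baylis–Hillman reaction with 8 gives the adduct F2, NBS/Me2S gives the Z-allylic bromide F3, and the indium Barbier reaction with 14 gives the hydroxy ester F4 (not isolated) and then the lactone F5; Zn dust in AcOH/THF/H2O cleaves the N–O bond and hydrolyses the acetal to give 17.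

Step 9 (Mitsunobu on a β-branched secondary alcohol with a weakly acidic, isomerisable acid; elimination or participation of the lactone carbonyl may compete). Fallback setting out from 17 and coming back at 19: 17 is converted with 4-nitrobenzenesulfonyl chloride and DMAP into the C9 nosylate F6, which is displaced with inversion by cesium angelate F7 (made from 18 and Cs2CO3) with 18-crown-6 in toluene to give 19; activation and substitution are separated, so no betaine has to be protonated by angelic acid.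

Step 10 (medium-ring closure and ligand control of C4 against an unknown macrocyclic bias). Fallback setting out from 19 and coming back at 22: 19 is cyclised with CrCl2/NiCl2 and the other ligand antipode (or no ligand) and the C4-epimeric dienol F8 is taken on; mCPBA, which epoxidises medium-ring Z-cycloalkenols trans to the hydroxyl, gives the trans-epoxy alcohol F9 with the same oxirane configuration as 21, and a Mitsunobu reaction with acetic acid (PPh3, DIAD) inverts C4 and delivers 22 directly.

Further compounds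
F1 | step 2 | (2S,5Z)-6-iodo-5-methyl-2-[(2,2,6,6-tetramethylpiperidin-1-yl)oxy]hex-5-enal | I/C=C(/C)CC[C@H](ON1C(C)(C)CCCC1(C)C)C=O
F2 | step 2 | analogue of 9 carrying the tetramethylpiperidinyloxy group at C9 in place of tert-butoxy (C3 epimers) | COC(=O)C(=C)C(O)[C@@H](ON1C(C)(C)CCCC1(C)C)CC/C(C)=C\I
F3 | step 2 | analogue of 10 carrying the tetramethylpiperidinyloxy group at C9 (2Z bromide) | COC(=O)/C(CBr)=C/[C@@H](ON1C(C)(C)CCCC1(C)C)CC/C(C)=C\I
F4 | step 2 | analogue of hydroxy ester 15 carrying the tetramethylpiperidinyloxy group at C9 | COC(=O)C(=C)[C@H]([C@@H](ON1C(C)(C)CCCC1(C)C)CC/C(C)=C\I)[C@@H](O)/C=C(\C)C(OC)OC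
F5 | step 2 | analogue of lactone 16 carrying the tetramethylpiperidinyloxy group at C9 | C=C1C(=O)O[C@@H](/C=C(\C)C(OC)OC)[C@H]1[C@@H](ON2C(C)(C)CCCC2(C)C)CC/C(C)=C\I
F6 | step 9 | C9 4-nitrobenzenesulfonate of 17 (C9 configuration retained) | C=C1C(=O)O[C@@H](/C=C(\C)C=O)[C@H]1[C@@H](OS(=O)(=O)c2ccc(cc2)[N+](=O)[O-])CC/C(C)=C\I
F7 | step 9 | cesium (2Z)-2-methylbut-2-enoate | C/C=C(/C)C(=O)[O-].[Cs+]
F8 | step 10 | (3aR,4R,7Z,9R,10E,11aS) dienol, the C4 epimer of 20 | C=C1C(=O)O[C@H]2/C=C(\C)[C@H](O)/C=C(/C)CC[C@@H](OC(=O)/C(C)=C\C)[C@@H]12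
F9 | step 10 | (3aR,4R,7S,8R,9S,10E,11aS) trans-epoxy alcohol, the C4 epimer of 21 | C=C1C(=O)O[C@H]2/C=C(\C)[C@H](O)[C@H]3O[C@@]3(C)CC[C@@H](OC(=O)/C(C)=C\C)[C@@H]12
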